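## The problem

The target joins two polyphenols through one methylene carbon. A (+)-catechin unit (ring A = benzo ring, ring C = pyran, ring B = catechol) carries at C8 a CH2 link to a hexasubstituted acylphloroglucinol, ring D. Counted from the acyl-bearing carbon, ring D carries: D1 (2R)-2-methylbutanoyl, D2 OH, D3 the bridging CH2, D4 OH, D5 CH3, D6 OCH3.

There are three stereocenters: C2 (R) and C3 (S) of ring C, trans to each other, and the (R) carbon next to the ketone. The chain center is separated from the ring centers by the flat ring D and the bridge, so neither set can control the other, and each must arrive with its configuration settled.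

The sensitive points are the six phenols and the secondary alcohol (oxidation, and base-induced opening of ring C at C2 once the 4'-phenol is free), the benzylic C2–O1 bond (acid, hydrogenolysis) and the ketone α-center (enolization).

Ring D sets the regiochemical problem: only one of its three oxygens is methylated, the one between the acyl and the C-methyl carbons, whereas direct O-methylation of an acylphloroglucinol prefers the oxygen para to the acyl group. A second selectivity question is the site of attachment on ring A, C8 against C6.

The enabling feature is that D1–D6–D5–D4 plus the ketone carbon map atom for atom onto C5–C4–C3–C2 and C6 of a 4-methoxy-3-methyl-2-pyranone. D2, D3 and the bridging CH2 are C1, C2 and C3 of a propanoate on catechin C8. Ring D is therefore a tetraketide that can be folded from two pieces of the right oxidation level, with the methyl ether already fixed.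

## Retrosynthesis

**18 ⇒ 17.** The last operation should only unmask, so the five O–CH2Ph bonds of 17 are cut. Benzyl is used on all five oxygens, O3 included, rather than a silyl ether at O3: one hydrogenolysis then ends the synthesis and the free polyphenol never meets fluoride, base or acid. The price is the slower cleavage of the one alkyl benzyl ether. Compound 17 is no simpler in skeleton than 18, but it tolerates the strong base of the key step. The forward reaction must cleave completely without touching the aryl ketone, the C2–O1 bond or any stereocenter.

**17 ⇒ 6 + 14.** Two ring D bonds are cut, D3–D4 and D1–D2. This returns the ester 6, whose C2 becomes D3 and whose C1 becomes D2, and the pyranone 14, whose C2 becomes D4 and whose C5 becomes D1. The neighbouring cuts are at the bridge (CH2–D3 or CH2–C8), a Friedel–Crafts union of two finished arenes. They would need ring D ready-made with its single methyl ether, which brings back the selective methylation. Folding an open triketo ester would give three undifferentiated oxygens. The chosen cut removes a whole hexasubstituted benzene ring: 6 is catechin with a three-carbon ester, and 14 is a small pyranone that already carries the ketone carbon, the methyl ether and the C-methyl group in the right order. The forward reaction must add the ester enolate to the lactone carbonyl, not to C4 or C6, must close by Claisen condensation, and must leave the sec-butyl center alone.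

**6 ⇒ 4 + 5.** The C8–CH2 bond is cut as an sp2–sp3 cross-coupling between bromide 4 and the zinc homoenolate 5. Against a Heck reaction with an acrylate followed by alkene reduction (two steps, with a reduction next to five benzyl ethers) or a formylation, olefination, reduction sequence (three steps), this installs the saturated ester in one step. The forward reaction must achieve oxidative addition into a hindered, electron-rich aryl bromide flanked by two oxygen substituents.

**4 ⇒ 3 ⇒ 2 ⇒ 1.** The C8–Br bond and the five benzyl ethers are removed in turn, back to catechin 1. Rings A, B and C and both ring C stereocenters are bought in 1. The forward steps must differentiate phenols from the alcohol (two-stage benzylation) and C8 from C6 (electrophilic bromination of the ring A diether, where C8 is the reactive site).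

**14 ⇒ 13 ⇒ 12 ⇒ 9 + 10, and 9 ⇒ 7.** The O–CH3 bond of 14 is cut to the hydroxypyranone 13 and the lactone C–O bond to the diketo ester 12. The C4–C5 bond of 12 is cut to the dianion of the keto ester 10 and the N-methoxy-N-methylamide 9 of acid 7. The amide is preferred to an acid chloride because it cannot form a ketene under the strongly basic acylation, which would racemize the center, and because it does not over-add. Compound 10 supplies the C-methyl group and the lactone carbonyl, and 7 supplies the ketone carbon and the (R) center. The forward sequence must keep that center intact and must methylate the 4-oxygen of the ambident pyranone anion.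

## Roads not taken

**Alternative 1:** The cut removes ring A itself: C4a–C8a, C5–C6 and C8–C8a. The components are the 3-benzyloxycyclobutenone A2, which carries a finished, benzyl-protected ring D on its C4 methylene, and the triisopropylsiloxyalkyne A3, which carries ring B as an (E)-cinnamyl group.

- **Forward key step:** On heating in toluene, A2 should open to a vinylketene that adds to A3. The adduct reopens and closes by 6π electrocyclization (Danheiser benzannulation) to the phenol A1, with the C8a hydroxyl free, C5 silylated and C7 benzylated.
- **Merits:** The benzannulation is a known, regioselective reaction class. It is convergent, and the C8/C6 question never arises because ring A is built around the diarylmethane.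
- **Weak points:** A1 is still open-chain and has neither ring C stereocenter. An asymmetric dihydroxylation of the alkene and a stereospecific cyclization must follow, and any shortfall in enantioselectivity shows up as diastereomers because of the existing (R) center. The skipped enyne of A3 can isomerize on heating. A2 presupposes a complete ring D with its single methyl ether, which is the very problem the pyranone fold removes, and needs a multi-step cyclobutenone synthesis as well.
- **Comparison:** This key step rests on firmer precedent than step 9, and the route would reach ring A analogues that 1 cannot supply. Against that, the chosen plan buys three rings and two stereocenters in 1, needs ten steps in all, and is backed by a fallback made only of known reactions.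

**Alternative 2:** The cut is C4–C4a. The precursor is the aryl ether A5, in which the ring A phenol (with the ring D benzyl group) is etherified by an (R)-benzylic carbon bearing ring B and an (S)-oxirane.

- **Forward key step:** BF3·OEt2 at low temperature or hexafluoroisopropanol activates the terminal epoxide. C4a attacks the CH2 carbon in a 6-endo Friedel–Crafts closure that releases the C3 hydroxyl and gives A4.
- **Merits:** The closure is of a known type for flavan-3-ols. The trans relation is set before cyclization, the C3 hydroxyl emerges free, and other configurations of ring C would be equally accessible.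
- **Weak points:** Both ring C stereocenters must be made. That needs an asymmetric epoxidation with kinetic resolution and an etherification with inversion at a benzylic carbon that ionizes easily because ring B is a dialkoxyphenyl group, using a phenol crowded by the ring D benzyl group. Under the acid of the key step the same benzylic C–O bond can ionize, and 5-exo attack at the internal epoxide carbon competes. Ring D must again be finished first.
- **Comparison:** This road is better in stereochemical flexibility and in the precedent of its ring closure. For the natural (2R,3S) series the chosen plan needs no stereocontrolled step and is several steps shorter.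

**Alternative 3:** The cuts are O1–C2 and C3–C4, the latter as a C3=C4 bond bearing a formyl group. The components are the ring A salicylaldehyde A7, which carries the ring D benzyl group, and the ring B cinnamaldehyde A8.

- **Forward key step:** With a diarylprolinol trimethylsilyl ether and an acid co-catalyst, the phenol adds to the iminium ion of A8 and the enamine condenses with the aryl aldehyde. Ring C closes as the (2R)-2-aryl-2H-chromene-3-carbaldehyde A6.
- **Merits:** The step is catalytic, enantioselective and convergent. Ring C forms in one step, and either enantiomer is available by choice of catalyst.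
- **Weak points:** A7 is a hexasubstituted benzene whose phenol sits between the formyl group and the bulky benzyl group, and whose aldehyde is deactivated by alkoxy donors. The iminium ion of electron-rich A8 is a weak acceptor. A6 can racemize by reversible ring opening. The formyl group must then be removed and the C3 hydroxyl introduced trans by hydroboration–oxidation, with C2 controlling C3. Ring D must again be complete beforehand.
- **Comparison:** In catalytic asymmetric convergence this road is superior, and it alone could deliver the unnatural flavan enantiomer with equal ease. The chosen plan has no enantio- or diastereoselective step at all, since the stereocenters come with 1 and 7, and its end game after ring formation is a single deprotection.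

Key step: step 9

Assumption: acid 7 is taken as the (R) enantiomer of high enantiomeric purity and reagent 5 as its commercial THF solution, both used as bought.

## Route

Step 1
Reactants: 1 (+)-catechin
Product: 2 5,7,3',4'-tetra-O-benzyl-(+)-catechin [(2R,3S)-5,7-bis(benzyloxy)-2-[3,4-bis(benzyloxy)phenyl]-3,4-dihydro-2H-chromen-3-ol]
Conditions: BnBr (4.4 equiv), K2CO3, DMF, 0 °C → rt
Reagents that add atoms: benzyl bromide, BrCc1ccccc1
Why: Williamson ether synthesis: K2CO3 ionizes only the four phenols, so the secondary alcohol stays free, and the mild base at room temperature avoids C-benzylation of ring A and opening of ring C; C2 and C3 are not touched.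

Step 2
Reactants: 2 5,7,3',4'-tetra-O-benzyl-(+)-catechin
Product: 3 3,5,7,3',4'-penta-O-benzyl-(+)-catechin [(2R,3S)-3,5,7-tris(benzyloxy)-2-[3,4-bis(benzyloxy)phenyl]-3,4-dihydro-2H-chromene]
Conditions: NaH, BnBr, n-Bu4NI (cat.), THF/DMF, 0 °C → rt
Reagents that add atoms: benzyl bromide, BrCc1ccccc1
Why: Williamson ether synthesis on the secondary alkoxide; no phenoxide is left that could open ring C and neither stereocenter bears an acidic hydrogen, so the (2R,3S) configuration is carried through.

Step 3
Reactants: 3 3,5,7,3',4'-penta-O-benzyl-(+)-catechin
Product: 4 8-bromo-3,5,7,3',4'-penta-O-benzyl-(+)-catechin [(2R,3S)-3,5,7-tris(benzyloxy)-2-[3,4-bis(benzyloxy)phenyl]-8-bromo-3,4-dihydro-2H-chromene]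
Conditions: N-bromosuccinimide (1.0 equiv), CH2Cl2, −78 °C → 0 °C
Reagents that add atoms: N-bromosuccinimide, O=C1CCC(=O)N1Br
Why: Electrophilic aromatic bromination: ring A is the most electron-rich arene, and of its two free positions C8 is the one that reacts in 5,7-di-O-alkylated flavan-3-ols while C6 is screened between two benzyloxy groups; one equivalent at low temperature without radical initiation spares the benzylic C–H bonds.

Step 4
Reactants: 4 8-bromo-3,5,7,3',4'-penta-O-benzyl-(+)-catechin; 5 (3-ethoxy-3-oxopropyl)zinc bromide
Product: 6 ethyl 3-[(2R,3S)-3,5,7,3',4'-penta-O-benzylcatechin-8-yl]propanoate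
Conditions: Pd(OAc)2 (5 mol %), 2-dicyclohexylphosphino-2',6'-dimethoxybiphenyl (SPhos, 10 mol %), 5 (2 equiv, 0.5 M in THF), THF, 60 °C
Reagents that add atoms: none
Why: Negishi coupling: the bulky, electron-rich biaryl phosphine lets zerovalent palladium insert into the C8–Br bond flanked by two oxygen substituents and speeds reductive elimination past β-hydride elimination, while the zinc homoenolate is too mild to attack its own ester or any ether; no base is present, so the stereocenters are safe.

Step 5
Reactants: 7 (2R)-2-methylbutanoic acid
Product: 9 (2R)-N-methoxy-N,2-dimethylbutanamide, via acyl imidazole 8 (not isolated)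
Conditions: 1,1'-carbonyldiimidazole (1.1 equiv), CH2Cl2, 0 °C → rt; then MeNH(OMe)·HCl (1.2 equiv), rt
Reagents that add atoms: N,O-dimethylhydroxylamine hydrochloride, CNOC.Cl; 1,1'-carbonyldiimidazole, O=C(n1ccnc1)n1ccnc1 (its imidazole is carried only in 8)
Why: Amide formation through the acyl imidazole, the first stage of a Weinreb ketone synthesis; activation and aminolysis need neither a strong base nor a ketene, so the (R) center next to the carbonyl is retained.

Step 6
Reactants: 10 ethyl 2-methyl-3-oxobutanoate (ethyl 2-methylacetoacetate); 9 (2R)-N-methoxy-N,2-dimethylbutanamide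
Product: 12 ethyl (6R)-2,6-dimethyl-3,5-dioxooctanoate, via dilithium dienediolate 11 (not isolated)
Conditions: 10 (1.5 equiv), LiN(iPr)2 (3.0 equiv), THF, 0 °C; then 9 (1.0 equiv), −78 → 0 °C; 1 M HCl
Reagents that add atoms: lithium diisopropylamide, [Li+].CC(C)[N-]C(C)C (lithium is carried only in 11)
Why: Acylation of a β-keto ester dianion at its terminal carbon by an N-methoxy-N-methylamide (Weinreb ketone synthesis): the chelated tetrahedral adduct survives until the quench, which prevents over-addition and proton transfer from the product, and the amide resists α-deprotonation, so the (R) center is retained.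

Step 7
Reactants: 12 ethyl (6R)-2,6-dimethyl-3,5-dioxooctanoate
Product: 13 6-[(2R)-butan-2-yl]-4-hydroxy-3-methyl-2H-pyran-2-one
Conditions: DBU (1.5 equiv), toluene, 80 °C
Reagents that add atoms: none
Why: Base-mediated enol lactonization (6-exo-trig acyl substitution of the C5 enol oxygen on the ethyl ester), driven by formation of the stabilized 4-hydroxy-2-pyranone anion; DBU deprotonates only the carbons between the carbonyl groups, not the sec-butyl methine.

Step 8
Reactants: 13 6-[(2R)-butan-2-yl]-4-hydroxy-3-methyl-2H-pyran-2-one
Product: 14 6-[(2R)-butan-2-yl]-4-methoxy-3-methyl-2H-pyran-2-one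
Conditions: Me2SO4 (1.2 equiv), K2CO3, acetone, reflux
Reagents that add atoms: dimethyl sulfate, COS(=O)(=O)OC
Why: O-Alkylation of the ambident pyranone anion: with the hard sulfate electrophile and K2CO3 in acetone the 4-oxygen is methylated to the 4-methoxy-2-pyranone rather than the 2-methoxy-4-pyranone, and carbonate is too weak to deprotonate the side-chain methine.

Step 9
Reactants: 6 ethyl 3-[(2R,3S)-3,5,7,3',4'-penta-O-benzylcatechin-8-yl]propanoate; 14 6-[(2R)-butan-2-yl]-4-methoxy-3-methyl-2H-pyran-2-one
Product: 17 (2R)-1-[2,4-dihydroxy-6-methoxy-5-methyl-3-({(2R,3S)-3,5,7-tris(benzyloxy)-2-[3,4-bis(benzyloxy)phenyl]-3,4-dihydro-2H-chromen-8-yl}methyl)phenyl]-2-methylbutan-1-one, via ester lithium enolate 15 (not isolated), via open-chain keto ester 16 (not isolated)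
Conditions: LiN(iPr)2 (1.0 equiv), THF, −78 °C; then 14 (1.2 equiv), −78 °C → rt, then 50 °C; 1 M HCl at 0 °C
Reagents that add atoms: lithium diisopropylamide, [Li+].CC(C)[N-]C(C)C (lithium is carried only in 15)
Why: Proposed new method: the lithium enolate 15 adds to the lactone carbonyl (C2) of 14, the tetrahedral alkoxide collapses with cleavage of the C2–O1 bond so that the ring oxygen leaves as the enolate of the sec-butyl ketone, and in the resulting open-chain enol ether 16 the former pyranone C5 attacks the ethyl ester in a Claisen condensation, after which loss of ethoxide and tautomerization give the phloroglucinol as its lithium phenolate; one equivalent of base suffices because everything after the first deprotonation is a proton shuffle. The closest known reaction types are the Claisen cyclization of 3,5,7-triketo esters to acylphloroglucinols, the Fujimoto–Belleau-type opening of enol lactones by carbanions and carbanion-induced ring transformations of 2-pyranones into benzenes. Ring D closes in a 6-(enolexo)-exo-trig mode, preorganized because the former C3=C4 double bond of the pyranone holds the nucleophilic carbon and the β-keto ester on the same side. No stereocenter is formed; the catechin centers carry no acidic hydrogen, and the (R) center of the acyl chain is shielded because the C5 methylene between the ketone and the enol ether is far more acidic than the sec-butyl methine and no excess base is present. The step needs 1,2-addition at C2 over conjugate addition at C4 or C6 and over deprotonation of the sec-butyl methine: a hard lithium enolate at −78 °C, the branched substituent at C6, the donor methoxy group at C4 next to the C3 methyl group and the tertiary nature of the competing C–H should secure this. It also needs Claisen over aldol closure: the aldol adduct of the benzyl-bearing carbon onto the sec-butyl ketone would hold a quaternary carbon and cannot aromatize, so it reverts and only the Claisen path ends in an arene. The methyl enol ether cannot migrate, so the single methoxy group of ring D is placed without any selective methylation.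

Step 10
Reactants: 17 the penta-O-benzyl ether of the target (ring D complete)
Product: 18 (2R)-1-[3-({(2R,3S)-2-(3,4-dihydroxyphenyl)-3,5,7-trihydroxy-3,4-dihydro-2H-chromen-8-yl}methyl)-2,4-dihydroxy-6-methoxy-5-methylphenyl]-2-methylbutan-1-one (target)
Conditions: H2 (1 atm), Pd(OH)2/C, THF/MeOH, rt
Reagents that add atoms: none
Why: Catalytic hydrogenolysis of benzyl ethers: the four aryl ethers cleave first and the secondary alkyl ether last under the same neutral conditions, while the chelated aryl ketone, the diarylmethane and the C2–O1 bond should be inert at 1 atm; no stereocenter is involved.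

## Compound list

1 | (+)-catechin, (2R,3S)-2-(3,4-dihydroxyphenyl)-3,4-dihydro-2H-chromene-3,5,7-triol | Oc1cc(O)c2c(c1)O[C@H](c1ccc(O)c(O)c1)[C@@H](O)C2 | starting material
2 | 5,7,3',4'-tetra-O-benzyl-(+)-catechin | c1c(OCc4ccccc4)cc(OCc4ccccc4)c3c1O[C@H](c2ccc(OCc4ccccc4)c(OCc4ccccc4)c2)[C@@H](O)C3 | intermediate
3 | 3,5,7,3',4'-penta-O-benzyl-(+)-catechin | c1c(OCc4ccccc4)cc(OCc4ccccc4)c3c1O[C@H](c2ccc(OCc4ccccc4)c(OCc4ccccc4)c2)[C@@H](OCc4ccccc4)C3 | intermediate
4 | 8-bromo-3,5,7,3',4'-penta-O-benzyl-(+)-catechin | Brc1c(OCc4ccccc4)cc(OCc4ccccc4)c3c1O[C@H](c2ccc(OCc4ccccc4)c(OCc4ccccc4)c2)[C@@H](OCc4ccccc4)C3 | intermediate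
5 | (3-ethoxy-3-oxopropyl)zinc bromide | CCOC(=O)CC[Zn]Br | starting material
6 | ethyl 3-[(2R,3S)-3,5,7,3',4'-penta-O-benzylcatechin-8-yl]propanoate | CCOC(=O)CCc1c(OCc4ccccc4)cc(OCc4ccccc4)c3c1O[C@H](c2ccc(OCc4ccccc4)c(OCc4ccccc4)c2)[C@@H](OCc4ccccc4)C3 | intermediate
7 | (2R)-2-methylbutanoic acid | CC[C@@H](C)C(=O)O | starting material
8 | (2R)-1-(1H-imidazol-1-yl)-2-methylbutan-1-one | CC[C@@H](C)C(=O)n1ccnc1 | intermediate (not isolated)
9 | (2R)-N-methoxy-N,2-dimethylbutanamide | CC[C@@H](C)C(=O)N(C)OC | intermediate
10 | ethyl 2-methyl-3-oxobutanoate (racemic) | CCOC(=O)C(C)C(C)=O | starting material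
11 | dilithium 1-ethoxy-2-methylbuta-1,3-diene-1,3-diolate (dianion of 10) | [Li+].[Li+].CCOC([O-])=C(C)C([O-])=C | intermediate (not isolated)
12 | ethyl (6R)-2,6-dimethyl-3,5-dioxooctanoate (C2 epimers and enol forms) | CC[C@@H](C)C(=O)CC(=O)C(C)C(=O)OCC | intermediate
13 | 6-[(2R)-butan-2-yl]-4-hydroxy-3-methyl-2H-pyran-2-one | CC[C@@H](C)C1=CC(O)=C(C)C(=O)O1 | intermediate
14 | 6-[(2R)-butan-2-yl]-4-methoxy-3-methyl-2H-pyran-2-one | CC[C@@H](C)C1=CC(OC)=C(C)C(=O)O1 | intermediate
15 | lithium enolate of 6 (lithium 1-ethoxy-3-aryl-prop-1-en-1-olate, aryl = penta-O-benzylcatechin-8-yl) | [Li+].CCOC([O-])=CCc1c(OCc4ccccc4)cc(OCc4ccccc4)c3c1O[C@H](c2ccc(OCc4ccccc4)c(OCc4ccccc4)c2)[C@@H](OCc4ccccc4)C3 | intermediate (not isolated)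
16 | ethyl (4E,8R)-5-methoxy-4,8-dimethyl-3,7-dioxo-2-[(penta-O-benzylcatechin-8-yl)methyl]dec-4-enoate (drawn as the neutral keto form; present in the flask as its lithium enolate; C2 unassigned) | CC[C@@H](C)C(=O)C/C(OC)=C(/C)C(=O)C(Cc1c(OCc4ccccc4)cc(OCc4ccccc4)c3c1O[C@H](c2ccc(OCc4ccccc4)c(OCc4ccccc4)c2)[C@@H](OCc4ccccc4)C3)C(=O)OCC | intermediate (not isolated)
17 | (2R)-1-[2,4-dihydroxy-6-methoxy-5-methyl-3-({(2R,3S)-3,5,7-tris(benzyloxy)-2-[3,4-bis(benzyloxy)phenyl]-3,4-dihydro-2H-chromen-8-yl}methyl)phenyl]-2-methylbutan-1-one | CC[C@@H](C)C(=O)c1c(O)c(Cc2c(OCc4ccccc4)cc(OCc4ccccc4)c3c2O[C@H](c2ccc(OCc4ccccc4)c(OCc4ccccc4)c2)[C@@H](OCc4ccccc4)C3)c(O)c(C)c1OC | intermediate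
18 | (2R)-1-[3-({(2R,3S)-2-(3,4-dihydroxyphenyl)-3,5,7-trihydroxy-3,4-dihydro-2H-chromen-8-yl}methyl)-2,4-dihydroxy-6-methoxy-5-methylphenyl]-2-methylbutan-1-one | CC[C@@H](C)C(=O)c1c(O)c(Cc2c(O)cc(O)c3c2O[C@H](c2ccc(O)c(O)c2)[C@@H](O)C3)c(O)c(C)c1OC | target

## Step count and least certain steps

Total step count: 10. Longest linear sequence: 6 steps (steps 1, 2, 3, 4, 9, 10 from 1; the pyranone branch from 7 also reaches 18 in six steps: 5, 6, 7, 8, 9, 10).

**Step 9 (proposed new method).** Four things may go wrong:
- Proton transfer from the sec-butyl methine of 14 to the ester enolate may outrun addition, which would erode the (R) center and return 6.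
- Addition at the crowded C2 (next to the C3 methyl group) may be slow enough that the ester enolate self-condenses on warming.
- Conjugate addition–elimination at C4 may displace methoxide.
- The sequence may stall at the open-chain stage as the stabilized β-keto ester enolate, and acidic work-up would then re-close it through oxygen, not carbon.

The fallback uses known reactions only. It sets out from 4 and 7 and comes back at 17.
- From 4, bromine–lithium exchange (n-BuLi, THF, −78 °C) and quench with DMF would give penta-O-benzyl-(+)-catechin-8-carbaldehyde F1. NaBH4 reduction would give (penta-O-benzyl-(+)-catechin-8-yl)methanol F2.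
- Ring D would be made as a separate arene. Friedel–Crafts acylation of bought 2-methylbenzene-1,3,5-triol F3 with acid 7 (BF3·OEt2, heat) gives (2R)-2-methyl-1-(2,4,6-trihydroxy-3-methylphenyl)butan-1-one F4.
- Benzylation of the two more accessible phenols of F4 (BnBr, K2CO3, acetone) leaves the chelated hydroxyl between acyl and methyl free, giving (2R)-1-[4,6-bis(benzyloxy)-2-hydroxy-3-methylphenyl]-2-methylbutan-1-one F5.
- Methylation of that last hydroxyl (MeI, K2CO3, DMF) gives (2R)-1-[4,6-bis(benzyloxy)-2-methoxy-3-methylphenyl]-2-methylbutan-1-one F6. Hydrogenolysis (H2, Pd/C) gives (2R)-1-(4,6-dihydroxy-2-methoxy-3-methylphenyl)-2-methylbutan-1-one F7.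
- Acid-catalysed Friedel–Crafts benzylation (Sc(OTf)3 cat. or CF3CO2H, CH2Cl2) of the single free ring position of F7 by the cation from F2 then gives 17.

**Step 4.** Oxidative addition of zerovalent palladium into the hindered, electron-rich C8–Br bond may be slow, so that protodebromination or consumption of the zinc reagent takes over. The fallback avoids palladium. It sets out from 4 and comes back at 6. Bromine–lithium exchange and formylation give penta-O-benzyl-(+)-catechin-8-carbaldehyde F1, as above. Horner–Wadsworth–Emmons olefination with triethyl phosphonoacetate (NaH, THF) gives ethyl (2E)-3-(penta-O-benzylcatechin-8-yl)prop-2-enoate F8. Homogeneous hydrogenation of the alkene (H2, RhCl(PPh3)3, benzene/EtOH), which leaves benzyl ethers alone, gives 6.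

**Step 8.** The ambident pyranone anion may be methylated at the lactone carbonyl oxygen instead of the 4-oxygen, or at C3. The fallback installs the methyl ether before the ring exists. It sets out from 10 and 9 and comes back at 14. Acid-catalysed reaction of 10 with trimethyl orthoformate (H2SO4 cat.) gives ethyl (2E)-3-methoxy-2-methylbut-2-enoate F9. Its lithium dienolate (LiN(iPr)2, THF, −78 °C) is acylated at the terminal carbon by 9 to give ethyl (2E,6R)-3-methoxy-2,6-dimethyl-5-oxooct-2-enoate F10. Enol lactonization (DBU, toluene, heat) then gives 14 directly.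

**Step 10.** Hydrogenolysis of the alkyl benzyl ether at O3 may stay incomplete after the aryl ethers are gone. Forcing may over-reduce (cleavage of the benzylic C2–O1 bond, reduction of the ketone), and the free polyphenol may oxidize during isolation. The fallback replaces surface hydrogenolysis by Lewis-acid cleavage, from 17 to 18 with no new compound: BCl3 with pentamethylbenzene as benzyl-cation scavenger, CH2Cl2, −78 °C, then methanol. The ring D ketone should be tied up as a boron chelate with its ortho phenol, which should protect the neighbouring methyl ether at this temperature.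

## Further compounds

F1 | step 9 | penta-O-benzyl-(+)-catechin-8-carbaldehyde | O=Cc1c(OCc4ccccc4)cc(OCc4ccccc4)c3c1O[C@H](c2ccc(OCc4ccccc4)c(OCc4ccccc4)c2)[C@@H](OCc4ccccc4)C3
F2 | step 9 | (penta-O-benzyl-(+)-catechin-8-yl)methanol | OCc1c(OCc4ccccc4)cc(OCc4ccccc4)c3c1O[C@H](c2ccc(OCc4ccccc4)c(OCc4ccccc4)c2)[C@@H](OCc4ccccc4)C3
F3 | step 9 | 2-methylbenzene-1,3,5-triol (bought, not made) | Cc1c(O)cc(O)cc1O
F4 | step 9 | (2R)-2-methyl-1-(2,4,6-trihydroxy-3-methylphenyl)butan-1-one | CC[C@@H](C)C(=O)c1c(O)cc(O)c(C)c1O
F5 | step 9 | (2R)-1-[4,6-bis(benzyloxy)-2-hydroxy-3-methylphenyl]-2-methylbutan-1-one | CC[C@@H](C)C(=O)c1c(O)c(C)c(OCc2ccccc2)cc1OCc1ccccc1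
F6 | step 9 | (2R)-1-[4,6-bis(benzyloxy)-2-methoxy-3-methylphenyl]-2-methylbutan-1-one | CC[C@@H](C)C(=O)c1c(OC)c(C)c(OCc2ccccc2)cc1OCc1ccccc1
F7 | step 9 | (2R)-1-(4,6-dihydroxy-2-methoxy-3-methylphenyl)-2-methylbutan-1-one | CC[C@@H](C)C(=O)c1c(OC)c(C)c(O)cc1O
F8 | step 4 | ethyl (2E)-3-[(2R,3S)-3,5,7,3',4'-penta-O-benzylcatechin-8-yl]prop-2-enoate | CCOC(=O)/C=C/c1c(OCc4ccccc4)cc(OCc4ccccc4)c3c1O[C@H](c2ccc(OCc4ccccc4)c(OCc4ccccc4)c2)[C@@H](OCc4ccccc4)C3
F9 | step 8 | ethyl (2E)-3-methoxy-2-methylbut-2-enoate | CCOC(=O)/C(C)=C(/OC)C
F10 | step 8 | ethyl (2E,6R)-3-methoxy-2,6-dimethyl-5-oxooct-2-enoate | CC[C@@H](C)C(=O)C/C(OC)=C(/C)C(=O)OCC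
F0 | step 10 | none | none
A1 | alternative 1 | ring A phenol: 5-(benzyloxy)-2-[(2E)-3-(3,4-bis(benzyloxy)phenyl)prop-2-enyl]-3-(triisopropylsilyloxy)-6-(ring D benzyl)phenol, ring D = 2,6-bis(benzyloxy)-4-methoxy-5-methyl-3-[(2R)-2-methylbutanoyl]phenyl | CC[C@@H](C)C(=O)c1c(OCc4ccccc4)c(Cc2c(OCc4ccccc4)cc(O[Si](C(C)C)(C(C)C)C(C)C)c(C/C=C/c5ccc(OCc4ccccc4)c(OCc4ccccc4)c5)c2O)c(OCc4ccccc4)c(C)c1OC
A2 | alternative 1 | 3-(benzyloxy)-4-({2,6-bis(benzyloxy)-4-methoxy-5-methyl-3-[(2R)-2-methylbutanoyl]phenyl}methyl)cyclobut-2-en-1-one | CC[C@@H](C)C(=O)c1c(OCc4ccccc4)c(CC2C(=O)C=C2OCc4ccccc4)c(OCc4ccccc4)c(C)c1OC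
A3 | alternative 1 | {[(4E)-5-[3,4-bis(benzyloxy)phenyl]pent-4-en-1-yn-1-yl]oxy}tri(propan-2-yl)silane | CC(C)[Si](OC#CC/C=C/c1ccc(OCc2ccccc2)c(OCc2ccccc2)c1)(C(C)C)C(C)C
A4 | alternative 2 | hexa-O-benzyl ether of the target with free C3 hydroxyl | CC[C@@H](C)C(=O)c1c(OCc4ccccc4)c(Cc2c(OCc4ccccc4)cc(OCc4ccccc4)c3c2O[C@H](c2ccc(OCc4ccccc4)c(OCc4ccccc4)c2)[C@@H](O)C3)c(OCc4ccccc4)c(C)c1OC
A5 | alternative 2 | ring A aryl ether of (R)-[3,4-bis(benzyloxy)phenyl][(2S)-oxiran-2-yl]methanol carrying the benzylated ring D benzyl group | CC[C@@H](C)C(=O)c1c(OCc4ccccc4)c(Cc2c(OCc4ccccc4)cc(OCc4ccccc4)cc2O[C@H](c2ccc(OCc4ccccc4)c(OCc4ccccc4)c2)[C@@H]2CO2)c(OCc4ccccc4)c(C)c1OC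
A6 | alternative 3 | (2R)-5,7-bis(benzyloxy)-2-[3,4-bis(benzyloxy)phenyl]-8-(ring D benzyl)-2H-chromene-3-carbaldehyde, ring D benzylated | CC[C@@H](C)C(=O)c1c(OCc4ccccc4)c(Cc2c(OCc4ccccc4)cc(OCc4ccccc4)c3c2O[C@H](c2ccc(OCc4ccccc4)c(OCc4ccccc4)c2)C(C=O)=C3)c(OCc4ccccc4)c(C)c1OC
A7 | alternative 3 | 4,6-bis(benzyloxy)-2-hydroxy-3-(ring D benzyl)benzaldehyde, ring D benzylated | CC[C@@H](C)C(=O)c1c(OCc4ccccc4)c(Cc2c(OCc4ccccc4)cc(OCc4ccccc4)c(C=O)c2O)c(OCc4ccccc4)c(C)c1OC
A8 | alternative 3 | (2E)-3-[3,4-bis(benzyloxy)phenyl]prop-2-enal | O=C/C=C/c1ccc(OCc2ccccc2)c(OCc2ccccc2)c1
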